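**Retrosynthetic overview**
1. Labels: the core is a bicyclo[3.3.1]nonane, C1 (benzoyl bridgehead)–C2(=O)–C3 (spiro)–C4(=O)–C5 (geranyl bridgehead)–C6H2–C7H–C8Me2, with C9(=O) bridging C1 and C5. Ring A is C1-C2-C3-C4-C5-C9, ring B is C1-C9-C5-C6-C7-C8, the cyclopentane is C3-Ca-Cb(isopropenyl)-Cc(Me2)-Cd, and Ce joins Cd to C7.
2. Feature: C1 and C5 are the two alpha carbons of the C9 ketone, and the C2 and C4 carbonyls both sit on quaternary C3. Ring A is therefore a ring-B cyclohexanone capped at both alpha carbons by a fully substituted malonyl unit. The axial positions at C1, C5 and C7 point to one face, and C7–Ce–Cd already ties that unit to this face.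
3. Disconnections: C1–benzoyl (bridgehead acylation, last). C4–C5 and C1–C2 (tethered double C-acylation of the C9 enol silane by the 1,1-bis(acid chloride) on C3). C5–geranyl (enolate alkylation). C3–Cd and Cb–Cc (radical (3+2) annulation of an isopropenylcyclopropane diester onto a C7 prenyl group).
4. Ring order: ring B first (organocatalytic Michael addition sets C7, then aldol closure). The cyclopentane follows. Ring A and both seven-membered cage rings are closed together in one step.
5. Order of events at the end: esters to acids to acid chlorides, and only then the enol silane, because an enol silane would not survive hydrolysis or oxalyl chloride.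

Key step: step 13

Assumption: the two trans adducts of step 8 differ only in the sense of the cyclopentane relative to C7, and they are taken to be separable by chromatography (preparative HPLC if silica is not enough).

Step 1
Reactants: 1 2-methylbut-3-en-2-ol; 2 ethyl vinyl ether
Product: 4 5-methylhex-4-enal, via allyl vinyl ether 3 (not isolated)
Conditions: H3PO4 (0.5 mol %), neat (excess 2), 150 °C, sealed vessel
Reagents that add atoms: none
Why: Acid-catalysed vinyl transfer gives the tertiary allyl vinyl ether 3, whose Claisen rearrangement delivers the gamma,delta-unsaturated aldehyde with the trisubstituted (prenyl-type) alkene; no stereocentre is formed.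

Step 2
Reactants: 4 5-methylhex-4-enal; 5 methyl vinyl ketone
Product: 6 (2S)-2-(3-methylbut-2-en-1-yl)-5-oxohexanal
Conditions: (S)-2-[methoxy(diphenyl)methyl]pyrrolidine (5 mol %), ethyl 3,4-dihydroxybenzoate (20 mol %), neat, 4 °C
Reagents that add atoms: none
Why: Enamine-catalysed asymmetric Michael addition, in which the E-enamine of 4 is shielded on one face by the CPh2(OMe) group, so the enone adds to the open face and sets the future C7 under catalyst control.

Step 3
Reactants: 6 (2S)-2-(3-methylbut-2-en-1-yl)-5-oxohexanal
Product: 7 (4S)-4-(3-methylbut-2-en-1-yl)cyclohex-2-en-1-one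
Conditions: LiOH, iPrOH, 23 °C
Reagents that add atoms: none
Why: Intramolecular aldol condensation in which only the pairing of methyl ketone enolate and aldehyde gives a six-membered ring (ring B), under mild hydroxide conditions that are used for such 2-substituted 5-oxohexanals because closure outruns epimerization of C7.

Step 4
Reactants: 7 (4S)-4-(3-methylbut-2-en-1-yl)cyclohex-2-en-1-one
Product: 8 trimethyl{[(3S,4S)-3-methyl-4-(3-methylbut-2-en-1-yl)cyclohex-1-en-1-yl]oxy}silane
Conditions: MeMgBr (1.3 equiv), CuBr·SMe2 (5 mol %), TMSCl (2 equiv), DMPU, THF, −78 °C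
Reagents that add atoms: methylmagnesium bromide C[Mg]Br; chlorotrimethylsilane C[Si](C)(C)Cl
Why: TMSCl-accelerated copper-catalysed conjugate addition places methyl on C8 anti to the C7 prenyl group (a centre that step 5 erases) and traps the enolate regiospecifically as the C9=C1 enol silane.

Step 5
Reactants: 8 trimethyl{[(3S,4S)-3-methyl-4-(3-methylbut-2-en-1-yl)cyclohex-1-en-1-yl]oxy}silane
Product: 9 (4S)-3-methyl-4-(3-methylbut-2-en-1-yl)cyclohex-2-en-1-one
Conditions: Pd(OAc)2 (10 mol %), O2 (1 atm), DMSO, 25 °C
Reagents that add atoms: none
Why: Saegusa–Ito oxidation, in which the palladium enolate at C1 loses the C8 hydride to restore the enone, now carrying the C8 methyl; the neutral medium should leave the gamma stereocentre C7 and the trisubstituted alkene untouched.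

Step 6
Reactants: 9 (4S)-3-methyl-4-(3-methylbut-2-en-1-yl)cyclohex-2-en-1-one
Product: 10 (4S)-3,3-dimethyl-4-(3-methylbut-2-en-1-yl)cyclohexan-1-one
Conditions: MeMgBr (1.5 equiv), CuI (10 mol %), THF, −20 → 0 °C; then aq NH4Cl
Reagents that add atoms: methylmagnesium bromide C[Mg]Br
Why: Copper-catalysed conjugate addition of a methyl Grignard reagent to a beta-methyl cyclohexenone, a reaction that tolerates hindered beta carbons, completes the C8 gem-dimethyl group without creating a stereocentre.

Step 7
Reactants: 11 dimethyl malonate; 12 (E)-1,4-dibromo-2-methylbut-2-ene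
Product: 14 dimethyl 2-(prop-1-en-2-yl)cyclopropane-1,1-dicarboxylate (racemic), via monoalkylated allylic bromide 13 (not isolated)
Conditions: NaOMe (2.1 equiv), MeOH, 0 °C → reflux
Reagents that add atoms: none
Why: The first SN2 alkylation should take the less hindered, prenyl-type CH2Br of 12, and the malonate anion of E-configured 13 cannot reach the far CH2Br, so it closes 3-exo in SN2' fashion; the minor 2-methyl-2-vinyl isomer is removed by distillation, and racemic 14 suffices because its stereocentre is lost on ring opening in step 8.

Step 8
Reactants: 10 (4S)-3,3-dimethyl-4-(3-methylbut-2-en-1-yl)cyclohexan-1-one; 14 dimethyl 2-(prop-1-en-2-yl)cyclopropane-1,1-dicarboxylate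
Product: 15 dimethyl (2S,4S)-2-{[(1S)-2,2-dimethyl-4-oxocyclohexyl]methyl}-3,3-dimethyl-4-(prop-1-en-2-yl)cyclopentane-1,1-dicarboxylate
Conditions: PhSSPh (20 mol %), AIBN (10 mol %), benzene, 80 °C, visible-light lamp; 14 added over 8 h to 10 (3 equiv, excess recovered)
Reagents that add atoms: none
Why: Thiyl-radical-catalysed (3+2) annulation of a vinylcyclopropane with an alkene: PhS• adds to the isopropenyl CH2 of 14, the cyclopropylcarbinyl radical opens to the electrophilic malonyl radical (C3), this adds to the CH end (Cd) of the electron-rich prenyl alkene, and the tertiary Cc radical closes 5-exo on the allyl sulfide carbon Cb through a chair-like transition state with the Ce arm pseudo-equatorial (2-substituted hex-5-enyl radical, trans product) before PhS• leaves and uncovers the isopropenyl group; C7 is too remote to bias the face of attack at Cd, so both trans adducts should form, and 15 is separated by chromatography from its diastereomer with inverted Cd and Cb and from the minor cis isomers.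

Step 9
Reactants: 15 the (3+2) adduct; 16 geranyl bromide
Product: 18 C5-geranyl keto diester (C5 epimers), via C5 lithium enolate 17 (not isolated)
Conditions: LDA (1.1 equiv), THF, −78 °C; then 16, DMPU, −78 → −20 °C
Reagents that add atoms: none
Why: Kinetic deprotonation should occur at C5 because C1 is a neopentyl methylene next to C8 and quaternary C3 has no proton, SN2 alkylation with the allylic bromide keeps the E geometry, and the C5 epimer ratio does not matter because C5 becomes sp2 in step 12.

Step 10
Reactants: 18 C5-geranyl keto diester
Product: 19 C5-geranyl keto diacid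
Conditions: KOH (10 equiv), MeOH–H2O, reflux; then 1 M HCl, 0 °C, pH 3
Reagents that add atoms: potassium hydroxide [K+].[OH-]
Why: Saponification of both hindered methyl esters with excess hydroxide, to which the ketone and the three alkenes are inert, followed by cold acidification so that the disubstituted malonic acid does not decarboxylate.

Step 11
Reactants: 19 C5-geranyl keto diacid
Product: 20 C5-geranyl keto bis(acid chloride)
Conditions: (COCl)2 (3 equiv), DMF (2 mol %), CH2Cl2, 0 → 23 °C; evaporation
Reagents that add atoms: oxalyl chloride O=C(Cl)C(=O)Cl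
Why: DMF-catalysed (Vilsmeier-type) chlorination turns both acids into acid chlorides, quaternary C3 excludes ketene formation so the dichloride is a stable pivaloyl-like compound, and all by-products leave as gases at a temperature at which trisubstituted alkenes are routinely carried through this reaction.

Step 12
Reactants: 20 C5-geranyl keto bis(acid chloride)
Product: 21 C5=C9 trimethylsilyl enol ether bis(acid chloride)
Conditions: TMSOTf (1.1 equiv), Et3N (1.5 equiv), Et2O, −20 → 0 °C; pentane, filtration under argon, evaporation; used at once
Reagents that add atoms: trimethylsilyl triflate C[Si](C)(C)OS(=O)(=O)C(F)(F)F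
Why: Soft enol silylation under equilibrating conditions should favour the tetrasubstituted C5=C9 enol silane over the C9=C1 isomer, which needs deprotonation of the neopentyl C1 methylene, while the two hindered acid chlorides have no alpha hydrogen and should not acylate the amine or the enol silane at this temperature without a Lewis acid.

Step 13
Reactants: 21 C5=C9 trimethylsilyl enol ether bis(acid chloride)
Product: 23 cage trione lacking the C1 benzoyl group, via C5-acylated keto acid chloride 22 (not isolated)
Conditions: MgBr2·OEt2 (4 equiv), iPr2NEt (3 equiv), CH2Cl2, 21 added over 10 h (final 1 mM), 0 → 40 °C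
Reagents that add atoms: none
Why: Proposed new method: MgBr2 binds the two acyl chloride oxygens on C3, the C5 end of the C5=C9 enol silane attacks the acyl chloride that stands cis to the Ce arm on the cyclopentane (future C4), chloride takes the silyl group, and the C4/C9 1,3-diketone of 22 then chelates divalent magnesium so that iPr2NEt can enolize C9 toward C1, its only remaining alpha C–H position, for attack on the second acyl chloride (future C2). The closest known reactions are the Effenberger cyclization of cyclohexanone enol ethers with malonyl dichloride, the Lewis-acid C-acylation of enol silanes with acid chlorides and the MgBr2·OEt2/iPr2NEt soft-enolization acylation of ketones with acid chlorides, whereas the tether and a fully substituted malonyl dichloride that cannot react through a ketene are untested. The C4–C5 bond closes the seven-membered ring C3-C4-C5-C6-C7-Ce-Cd in a 7-(enolexo)-exo-trig mode, and the single C1–C2 bond closes ring A in a 6-(enolendo)-exo-trig mode together with the seven-membered ring C1-C2-C3-Cd-Ce-C7-C8 in a 7-(enolexo)-exo-trig mode. C5 and C1 are set by C7, because the tether C7–Ce–Cd lets C3 reach only the ring-B face that carries the axial arm, and C3 is set by Cd, because on that face only the pairing of the cis acyl group with C5 and the trans acyl group with C1 leaves Ca outside the cage. The step needs C- over O-acylation (O-attack would need a nine-membered ring in the first event, and in the second the magnesium on the C9 oxygen and the position of C2 above C1 disfavour the six-membered enol lactone), reaction of the enol silane rather than the three alkenes (orders of magnitude less nucleophilic, and the amine takes up HCl) and cyclization over oligomerization (slow addition at high dilution). The product should neither revert nor epimerize, since C3 and C5 are quaternary and the bridgehead C1–H cannot enolize.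

Step 14
Reactants: 23 cage trione lacking the C1 benzoyl group; 24 benzoyl chloride
Product: 26 target CNP0110731.1, via C1-lithio cage trione 25 (not isolated)
Conditions: LiTMP (1.5 equiv), THF, −78 → −40 °C; then 24 (2 equiv), −78 → 0 °C
Reagents that add atoms: none
Why: Bridgehead lithiation and acylation as practised on bicyclo[3.3.1]nonanetriones: C1–H is the only hydrogen alpha to a carbonyl in 23 and is acidified by the C2 and C9 carbonyls, the hindered amide should not add to the non-enolizable diketone units, and carbanion 25 cannot invert inside the cage, so benzoyl enters with retention.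

**Compound list**
1 | 2-methylbut-3-en-2-ol | C=CC(C)(C)O | starting material
2 | ethyl vinyl ether | C=COCC | starting material
3 | 2-methylbut-3-en-2-yl vinyl ether | C=CC(C)(C)OC=C | intermediate
4 | 5-methylhex-4-enal | CC(C)=CCCC=O | intermediate
5 | methyl vinyl ketone | C=CC(C)=O | starting material
6 | (2S)-2-(3-methylbut-2-en-1-yl)-5-oxohexanal | CC(C)=CC[C@@H](C=O)CCC(C)=O | intermediate
7 | (4S)-4-(3-methylbut-2-en-1-yl)cyclohex-2-en-1-one | CC(C)=CC[C@@H]1CCC(=O)C=C1 | intermediate
8 | trimethyl{[(3S,4S)-3-methyl-4-(3-methylbut-2-en-1-yl)cyclohex-1-en-1-yl]oxy}silane (methyl trans to prenyl) | CC(C)=CC[C@@H]1CCC(O[Si](C)(C)C)=C[C@H]1C | intermediate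
9 | (4S)-3-methyl-4-(3-methylbut-2-en-1-yl)cyclohex-2-en-1-one | CC(C)=CC[C@@H]1CCC(=O)C=C1C | intermediate
10 | (4S)-3,3-dimethyl-4-(3-methylbut-2-en-1-yl)cyclohexan-1-one (ring B; ring carbon 4 is C7) | CC(C)=CC[C@@H]1CCC(=O)CC1(C)C | intermediate
11 | dimethyl malonate | COC(=O)CC(=O)OC | starting material
12 | (E)-1,4-dibromo-2-methylbut-2-ene | BrC/C=C(/CBr)C | starting material
13 | dimethyl 2-[(2E)-4-bromo-3-methylbut-2-en-1-yl]malonate | COC(=O)C(C/C=C(\C)CBr)C(=O)OC | intermediate
14 | dimethyl 2-(prop-1-en-2-yl)cyclopropane-1,1-dicarboxylate (racemic) | C=C(C)C1CC1(C(=O)OC)C(=O)OC | intermediate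
15 | dimethyl (2S,4S)-2-{[(1S)-2,2-dimethyl-4-oxocyclohexyl]methyl}-3,3-dimethyl-4-(prop-1-en-2-yl)cyclopentane-1,1-dicarboxylate (Ce arm and isopropenyl trans) | C=C(C)[C@@H]1CC(C(=O)OC)(C(=O)OC)[C@@H](C[C@@H]2CCC(=O)CC2(C)C)C1(C)C | intermediate
16 | geranyl bromide | BrC/C=C(\C)CCC=C(C)C | starting material
17 | C5=C9 lithium enolate of 15 | C=C(C)[C@@H]1CC(C(=O)OC)(C(=O)OC)[C@@H](C[C@@H]2CC=C(O[Li])CC2(C)C)C1(C)C | intermediate
18 | C5-geranyl keto diester (Cb S, Cd S, C7 now R by priority change only; C5 epimers) | C=C(C)[C@@H]1CC(C(=O)OC)(C(=O)OC)[C@@H](C[C@@H]2CC(C/C=C(\C)CCC=C(C)C)C(=O)CC2(C)C)C1(C)C | intermediate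
19 | C5-geranyl keto diacid (C5 epimers) | C=C(C)[C@@H]1CC(C(=O)O)(C(=O)O)[C@@H](C[C@@H]2CC(C/C=C(\C)CCC=C(C)C)C(=O)CC2(C)C)C1(C)C | intermediate
20 | C5-geranyl keto bis(acid chloride) (C5 epimers) | C=C(C)[C@@H]1CC(C(Cl)=O)(C(Cl)=O)[C@@H](C[C@@H]2CC(C/C=C(\C)CCC=C(C)C)C(=O)CC2(C)C)C1(C)C | intermediate
21 | cyclopentane-1,1-dicarbonyl dichloride tethered through Ce to the C5=C9 trimethylsilyl enol ether of ring B (Cb S, Cd S, C7 R) | C=C(C)[C@@H]1CC(C(Cl)=O)(C(Cl)=O)[C@@H](C[C@@H]2CC(C/C=C(\C)CCC=C(C)C)=C(O[Si](C)(C)C)CC2(C)C)C1(C)C | intermediate
22 | C5-acylated keto acid chloride (C4–C5 formed; C4 cis to Ce on the cyclopentane; remaining COCl over C1) | C=C(C)[C@@H]1C[C@@]2(C(Cl)=O)C(=O)[C@@]3(C/C=C(\C)CCC=C(C)C)C[C@@H](C[C@H]2C1(C)C)C(C)(C)CC3=O | intermediate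
23 | cage trione with C1–H (C2, C4 and Ce on one face of ring B; Ca exo on C3) | C=C(C)[C@@H]1C[C@@]23C(=O)[C@@]4(C/C=C(\C)CCC=C(C)C)C[C@@H](C[C@H]2C1(C)C)C(C)(C)[C@H](C4=O)C3=O | intermediate
24 | benzoyl chloride | O=C(Cl)c1ccccc1 | starting material
25 | C1-lithio cage trione | C=C(C)[C@@H]1C[C@@]23C(=O)[C@@]4(C/C=C(\C)CCC=C(C)C)C[C@@H](C[C@H]2C1(C)C)C(C)(C)[C@]([Li])(C4=O)C3=O | intermediate
26 | CNP0110731.1 | C=C(C)[C@@H]1C[C@@]23C(=O)[C@@]4(C/C=C(\C)CCC=C(C)C)C[C@@H](C[C@H]2C1(C)C)C(C)(C)[C@](C(=O)c1ccccc1)(C4=O)C3=O | target

Total step count: 14. Longest linear sequence: 13 (steps 1–6 and 8–14; step 7 is the side branch).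

**Steps most likely to fail**

1. Step 13.
 - What may go wrong: the C9 enolate may be O-acylated by the second acyl chloride to give a six-membered enol lactone. The trans acyl chloride may attack C5 first, which leaves the other acyl group out of reach of C1. The hindered acyl chlorides may react so slowly that intermolecular acylation takes over.
 - Fallback (known chemistry, from 18 back to 23): the same two bonds are made by aldol addition instead of acylation. LiAlH4 reduces both esters and the ketone of 18 to the triol F1. Swern oxidation gives the keto dialdehyde F2. Reversible double intramolecular aldol addition under a non-nucleophilic base (DBU, CH2Cl2) funnels the material into the cage keto diol F3. Dess–Martin periodinane oxidizes both carbinols to give 23.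

2. Step 8.
 - What may go wrong: the ring-opened malonyl radical may add to the isopropenyl group of a second molecule of 14 (oligomerization) faster than to the hindered trisubstituted alkene. There is also no facial bias at Cd and only a moderate trans preference at Cb.
 - Fallback (from 10 back to 15): the intermolecular radical addition is replaced by polar bond formation, and only the ring closure remains radical. Ozonolysis of the prenyl group gives the keto aldehyde F4. Knoevenagel condensation with 11 gives the alkylidene malonate F5. Copper-catalysed 1,4-addition of isopropenylmagnesium bromide gives the isopropenyl adduct F6. At this stage the Cd epimers can be separated, or a chiral ligand on copper can be screened for reagent control. NaH and prenyl bromide give the prenylated malonate F7. Hydrogen-atom-transfer cycloisomerization (Co(salen)Cl, PhSiH3) then generates the tertiary Cc radical from the 1,1-disubstituted alkene. This radical closes 5-exo on the prenyl alkene and loses a hydrogen atom to give 15.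

3. Step 14.
 - What may go wrong: the hindered bridgehead carbanion beside C8 may be captured too slowly by benzoyl chloride, so that the amide consumes the acyl chloride or the anion decays.
 - Fallback (from 23 back to 26): the LiTMP anion is quenched with the small electrophile I2 to give the bridgehead iodide F8. Iodine–magnesium exchange with iPrMgCl·LiCl and addition to benzaldehyde give the bridgehead carbinol F9. Dess–Martin oxidation gives 26.

Further compounds
F1 | step 13 | triol from full reduction of 18 | C=C(C)[C@@H]1CC(CO)(CO)[C@@H](C[C@@H]2CC(C/C=C(\C)CCC=C(C)C)C(O)CC2(C)C)C1(C)C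
F2 | step 13 | keto dialdehyde | C=C(C)[C@@H]1CC(C=O)(C=O)[C@@H](C[C@@H]2CC(C/C=C(\C)CCC=C(C)C)C(=O)CC2(C)C)C1(C)C
F3 | step 13 | cage keto diol (C2 and C4 carbinols, epimers) | C=C(C)[C@@H]1C[C@@]23C(O)[C@@]4(C/C=C(\C)CCC=C(C)C)C[C@@H](C[C@H]2C1(C)C)C(C)(C)[C@H](C4=O)C3O
F4 | step 8 | 2-[(1S)-2,2-dimethyl-4-oxocyclohexyl]acetaldehyde | O=CC[C@@H]1CCC(=O)CC1(C)C
F5 | step 8 | alkylidene malonate of F4 | COC(=O)C(=CC[C@@H]1CCC(=O)CC1(C)C)C(=O)OC
F6 | step 8 | isopropenyl adduct (Cd as in 15) | COC(=O)C(C(=O)OC)[C@@H](C[C@@H]1CCC(=O)CC1(C)C)C(C)=C
F7 | step 8 | prenylated malonate | COC(=O)C(CC=C(C)C)(C(=O)OC)[C@@H](C[C@@H]1CCC(=O)CC1(C)C)C(C)=C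
F8 | step 14 | bridgehead iodide | C=C(C)[C@@H]1C[C@@]23C(=O)[C@@]4(C/C=C(\C)CCC=C(C)C)C[C@@H](C[C@H]2C1(C)C)C(C)(C)[C@](I)(C4=O)C3=O
F9 | step 14 | bridgehead carbinol (carbinol epimers) | C=C(C)[C@@H]1C[C@@]23C(=O)[C@@]4(C/C=C(\C)CCC=C(C)C)C[C@@H](C[C@H]2C1(C)C)C(C)(C)[C@](C(O)c1ccccc1)(C4=O)C3=O
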